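Ring B of the target (C1–C4, C4a, C8a) is a 7,8-dioxygenated naphthalene-2,3-dicarboxylate that has taken up an aryl anion at C1 and a proton at C2. C3=C4 is what remains of the arene. Everything rests on the C1–aryl disconnection. 3,4-Bis(benzyloxy)phenyllithium adds to C1 of a flat naphthalene whose C2 carboxyl is an (R)-4-tert-butyloxazoline and whose C3 carboxyl is a tert-butyl ester. This one operation forms the C1–aryl bond, dearomatises ring B, and sets C1 (auxiliary) and C2 (equilibration to trans). Auxiliary removal, two invertive Mitsunobu esterifications with an (S)-aryllactate and one global debenzylation complete the synthesis.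

Key step: step 12

Remark on numbering: all bicyclic compounds carry the locants of the target. C1 = CH(aryl), C2, C3, C4, ring A = C4a–C8a with O7 and O8, and C8 is next to C8a.
Assumption: the sense of induction follows the accepted model for 4-alkyl-naphthyloxazolines, in which nitrogen-bound lithium delivers the aryl group anti to the C4′ substituent in the s-cis N=C–C2=C1 rotamer. On that model the (R)-oxazoline gives (1R).

Step 1
Reactants: 1 2-bromo-3-hydroxy-4-methoxybenzaldehyde (2-bromoisovanillin)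
Product: 2 2-bromo-3,4-dihydroxybenzaldehyde
Conditions: BBr3 (2.5 equiv), CH2Cl2, −78 → 23 °C; H2O
Reagents that add atoms: none
Why: Lewis-acid cleavage of an aryl methyl ether, in which boron is anchored by the neighbouring phenol and bromide attacks the methyl group, while the aldehyde and the aryl bromide are left alone.

Step 2
Reactants: 2 2-bromo-3,4-dihydroxybenzaldehyde
Product: 3 3,4-bis(benzyloxy)-2-bromobenzaldehyde
Conditions: BnBr (2.3 equiv), K2CO3, DMF, 60 °C
Reagents that add atoms: benzyl bromide, BrCc1ccccc1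
Why: Williamson ether synthesis on both phenoxides; benzyl ethers should survive organolithiums, aqueous acid and base, borohydride, chlorite and TFA, and they all fall in the last step.

Step 3
Reactants: 3 3,4-bis(benzyloxy)-2-bromobenzaldehyde
Product: 4 2-[3,4-bis(benzyloxy)-2-bromophenyl]-1,3-dioxolane
Conditions: ethylene glycol, p-TsOH (cat.), toluene, reflux, Dean–Stark
Reagents that add atoms: ethylene glycol, OCCO
Why: Acid-catalysed acetalisation with azeotropic removal of water masks the future C4 aldehyde, so that the two formyl carbons stay distinguishable and the aldehyde tolerates butyllithium.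

Step 4
Reactants: 4 2-[3,4-bis(benzyloxy)-2-bromophenyl]-1,3-dioxolane
Product: 6 2,3-bis(benzyloxy)-6-(1,3-dioxolan-2-yl)benzaldehyde, via [2,3-bis(benzyloxy)-6-(1,3-dioxolan-2-yl)phenyl]lithium 5 (not isolated)
Conditions: n-BuLi (1.05 equiv), THF, −78 °C; DMF, −78 → 0 °C; H2O
Reagents that add atoms: N,N-dimethylformamide, CN(C)C=O; n-butyllithium, [Li]CCCC (lithium in 5 only)
Why: Bromine–lithium exchange is faster at −78 °C than benzylic deprotonation, and Bouveault-type formylation of the chelated aryllithium places the future C1 carbon next to the carbon that bears O8.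

Step 5
Reactants: 7 triethyl phosphonoacetate; 8 tert-butyl bromoacetate
Product: 9 4-tert-butyl 1-ethyl 2-(diethoxyphosphoryl)butanedioate (racemic)
Conditions: NaH, THF, 0 °C; 8, 0 → 23 °C
Reagents that add atoms: none
Why: SN2 alkylation of the stabilised phosphonate carbanion puts the ethyl ester on the phosphonate carbon (future C2) and the tert-butyl ester on the CH2 arm (future C3).

Step 6
Reactants: 6 2,3-bis(benzyloxy)-6-(1,3-dioxolan-2-yl)benzaldehyde; 9 4-tert-butyl 1-ethyl 2-(diethoxyphosphoryl)butanedioate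
Product: 10 4-tert-butyl 1-ethyl (E)-2-{[2,3-bis(benzyloxy)-6-(1,3-dioxolan-2-yl)phenyl]methylidene}butanedioate
Conditions: 9 (1.2 equiv), NaH, THF, 0 °C; 6, 0 → 40 °C
Reagents that add atoms: none
Why: Horner–Wadsworth–Emmons olefination of the only free aldehyde forms C1=C2, and the E isomer (aryl cis to the CH2CO2t-Bu arm) should prevail; any Z isomer is not lost, since step 7 equilibrates the alkene through its dienolate.

Step 7
Reactants: 10 4-tert-butyl 1-ethyl (E)-2-{[2,3-bis(benzyloxy)-6-(1,3-dioxolan-2-yl)phenyl]methylidene}butanedioate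
Product: 12 3-tert-butyl 2-ethyl 7,8-bis(benzyloxy)naphthalene-2,3-dicarboxylate, via 4-tert-butyl 1-ethyl (E)-2-{[2,3-bis(benzyloxy)-6-formylphenyl]methylidene}butanedioate 11 (not isolated)
Conditions: 1 M HCl (cat.), THF, 23 °C; extractive work-up; DBU, toluene, 23 → 60 °C
Reagents that add atoms: water, O (aldehyde oxygen of 11 only, lost again on aromatisation)
Why: Mild acid frees the aldehyde (the para benzyloxy group stabilises the oxocarbenium ion and the tert-butyl ester is untouched), and DBU then drives an intramolecular vinylogous aldol condensation of the CH2 arm onto it (C3–C4 bond), with loss of water pulled by aromatisation.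

Step 8
Reactants: 12 3-tert-butyl 2-ethyl 7,8-bis(benzyloxy)naphthalene-2,3-dicarboxylate
Product: 13 7,8-bis(benzyloxy)-3-(tert-butoxycarbonyl)naphthalene-2-carboxylic acid
Conditions: LiOH·H2O (3 equiv), THF–EtOH–H2O, 40 °C; 1 M HCl, 0 °C, to pH 3
Reagents that add atoms: lithium hydroxide, [Li+].[OH-]
Why: Saponification (BAc2) distinguishes the two esters, because hydroxide does not attack the tert-butyl ester carbonyl.

Step 9
Reactants: 13 7,8-bis(benzyloxy)-3-(tert-butoxycarbonyl)naphthalene-2-carboxylic acid; 14 (R)-tert-leucinol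
Product: 15 tert-butyl 7,8-bis(benzyloxy)-2-{[(2R)-1-hydroxy-3,3-dimethylbutan-2-yl]carbamoyl}naphthalene-3-carboxylate
Conditions: EDC·HCl, HOBt, CH2Cl2, 0 → 23 °C
Reagents that add atoms: none
Why: Carbodiimide/HOBt amide coupling acylates the amine in preference to the primary alcohol, does not touch the stereocentre, and is mild enough to avoid imide formation with the neighbouring ester.

Step 10
Reactants: 15 tert-butyl 7,8-bis(benzyloxy)-2-{[(2R)-1-hydroxy-3,3-dimethylbutan-2-yl]carbamoyl}naphthalene-3-carboxylate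
Product: 17 tert-butyl 7,8-bis(benzyloxy)-2-[(4R)-4-tert-butyl-4,5-dihydro-1,3-oxazol-2-yl]naphthalene-3-carboxylate, via primary mesylate of 15, compound 16 (not isolated)
Conditions: MsCl (1.2 equiv), Et3N (3 equiv), CH2Cl2, 0 → 40 °C
Reagents that add atoms: methanesulfonyl chloride, CS(=O)(=O)Cl (mesyl group in 16 only)
Why: Mesylation of the primary alcohol and 5-exo-tet displacement by the amide oxygen (cyclodehydration to the oxazoline) take place at the CH2 carbon, so the stereocentre keeps its (R) configuration.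

Step 11
Reactants: 18 4-bromocatechol
Product: 19 4-bromo-1,2-bis(benzyloxy)benzene
Conditions: BnBr (2.3 equiv), K2CO3, DMF, 60 °C
Reagents that add atoms: benzyl bromide, BrCc1ccccc1
Why: Williamson ether synthesis gives the one aryl bromide that serves both as the C1 aryl donor (step 12) and as the source of both side-chain arenes (step 15).

Step 12
Reactants: 17 tert-butyl 7,8-bis(benzyloxy)-2-[(4R)-4-tert-butyl-4,5-dihydro-1,3-oxazol-2-yl]naphthalene-3-carboxylate; 19 4-bromo-1,2-bis(benzyloxy)benzene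
Product: 23 tert-butyl (1R,2S)-7,8-bis(benzyloxy)-1-[3,4-bis(benzyloxy)phenyl]-2-[(4R)-4-tert-butyl-4,5-dihydro-1,3-oxazol-2-yl]-1,2-dihydronaphthalene-3-carboxylate (trans), via 3,4-bis(benzyloxy)phenyllithium 20 (not isolated), via lithium aza-enolate 21 (not isolated), via (1R,2R)-cis-dihydronaphthalene 22 (not isolated)
Conditions: 19 (1.5 equiv), t-BuLi (3.0 equiv), THF, −78 °C; 17 in THF, −78 → −40 °C; MeOH (excess), −78 → 23 °C, under Ar
Reagents that add atoms: tert-butyllithium, [Li]C(C)(C)C (lithium in 20 and 21 only)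
Why: Aryllithium 20 binds the oxazoline nitrogen of 17 in the s-cis N=C–C2=C1 rotamer and passes its aryl group to C1, a 1,4-addition across the azadiene that dearomatises ring B only and leaves the lithium aza-enolate 21, still conjugated with C3=C4. The closest known reaction type is this very one, the diastereoselective dearomatising conjugate addition of organolithiums to chiral 2-naphthyloxazolines; one skeletal bond is formed and no ring is closed. C1 is controlled by the auxiliary: the C4′ tert-butyl group shields one side of the nitrogen-bound lithium, the aryl group enters anti to it, and with the (R)-oxazoline this is the face that gives (1R). C2 is controlled by thermodynamics: methanol protonates 21 at C2 anti to the pseudo-axial aryl group (mainly cis-22), and the lithium methoxide so formed epimerises C2 through the same aza-enolate to trans-23, in which aryl and oxazoline are both pseudo-axial, clear of the peri O8 ether and of the in-plane C3 ester. The step needs attack at C1 rather than at C4 or a carbonyl, which is secured by pre-complexation at the nitrogen next to C1 (with O8 nearby as a possible second contact for lithium) and by the tert-butyl ester, which is hindered and is twisted out of conjugation by its ortho neighbour so that C4 is not activated. It also needs an aza-enolate that meets no electrophile but a proton, hence t-BuLi (2 equiv per bromide), which destroys its own alkyl bromide, and it needs protonation at C2 rather than C4, the outcome that keeps C3=C4 conjugated with ring A and the ester.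

Step 13
Reactants: 23 trans-dihydronaphthalene oxazoline
Product: 26 tert-butyl (1R,2S)-7,8-bis(benzyloxy)-1-[3,4-bis(benzyloxy)phenyl]-2-formyl-1,2-dihydronaphthalene-3-carboxylate, via N-methyloxazolinium triflate 24 (not isolated), via N-methyloxazolidine 25 (not isolated)
Conditions: MeOTf, CH2Cl2, 23 °C; NaBH4, THF–MeOH, 0 °C; (CO2H)2, THF–H2O, 23 °C (crude intermediates carried on)
Reagents that add atoms: water, O (aldehyde oxygen); methyl triflate, COS(=O)(=O)C(F)(F)F (methyl group in 24 and 25 only, leaves with the auxiliary)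
Why: This is the standard reductive unmasking of an oxazoline (N-methylation, borohydride reduction to the N,O-acetal, mild acid hydrolysis), to which the enoate, the tert-butyl ester and the benzyl ethers are inert, and the enolisable C2 already holds the favoured trans arrangement.

Step 14
Reactants: 26 trans-2-formyl-dihydronaphthalene
Product: 27 (1R,2S)-7,8-bis(benzyloxy)-1-[3,4-bis(benzyloxy)phenyl]-3-(tert-butoxycarbonyl)-1,2-dihydronaphthalene-2-carboxylic acid
Conditions: NaClO2, NaH2PO4, 2-methyl-2-butene (excess), t-BuOH–THF–H2O, 0 → 23 °C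
Reagents that add atoms: sodium chlorite, [Na+].[O-]Cl=O
Why: Pinnick oxidation works at buffered pH without enolising C2, and the alkene scavenger removes hypochlorous acid before it can chlorinate the electron-rich rings.

Step 15
Reactants: 19 4-bromo-1,2-bis(benzyloxy)benzene; 28 methyl (S)-glycidate
Product: 30 methyl (S)-3-[3,4-bis(benzyloxy)phenyl]-2-hydroxypropanoate, via 3,4-bis(benzyloxy)phenylmagnesium bromide 29 (not isolated)
Conditions: Mg, THF, 40 °C; CuI (10 mol %), 28, THF, −40 → −20 °C; aqueous work-up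
Reagents that add atoms: magnesium, [Mg] (in 29 only)
Why: Copper-catalysed SN2 opening of the glycidic ester by the aryl Grignard reagent at the unsubstituted carbon is faster than ester attack at low temperature, and it leaves the C2–O bond untouched, so the (S) configuration is carried over.

Step 16
Reactants: 30 methyl (S)-3-[3,4-bis(benzyloxy)phenyl]-2-hydroxypropanoate
Product: 31 benzyl (S)-3-[3,4-bis(benzyloxy)phenyl]-2-hydroxypropanoate
Conditions: BnOH (5 equiv), Ti(Oi-Pr)4 (10 mol %), toluene, 100 °C, MeOH distilled off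
Reagents that add atoms: benzyl alcohol, OCc1ccccc1
Why: Titanate-mediated transesterification is neutral, is accelerated by chelation of the α-hydroxy ester and does not touch the stereocentre, and the benzyl ester will fall together with the ethers in the last step.

Step 17
Reactants: 27 trans-C2 acid; 31 benzyl (S)-3-[3,4-bis(benzyloxy)phenyl]-2-hydroxypropanoate
Product: 32 C2 (R)-lactate ester: 3-tert-butyl 2-{(2R)-1-(benzyloxy)-3-[3,4-bis(benzyloxy)phenyl]-1-oxopropan-2-yl} (1R,2S)-7,8-bis(benzyloxy)-1-[3,4-bis(benzyloxy)phenyl]-1,2-dihydronaphthalene-2,3-dicarboxylate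
Conditions: 31 (1.3 equiv), PPh3, DIAD, THF, 0 → 23 °C
Reagents that add atoms: none
Why: In this Mitsunobu esterification the carboxylate of 27 displaces the oxyphosphonium salt of (S)-31 by SN2 with inversion, which sets the (R) carbinol centre without activating the epimerisable C2 acyl group, and C3 is still blocked, so no vicinal diacid can divert to a cyclic anhydride.

Step 18
Reactants: 32 C2 (R)-lactate ester, C3 tert-butyl ester
Product: 33 (1R,2S)-7,8-bis(benzyloxy)-1-[3,4-bis(benzyloxy)phenyl]-2-({(2R)-1-(benzyloxy)-3-[3,4-bis(benzyloxy)phenyl]-1-oxopropan-2-yl}oxycarbonyl)-1,2-dihydronaphthalene-3-carboxylic acid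
Conditions: TFA–CH2Cl2 (1:4), 0 → 23 °C
Reagents that add atoms: none
Why: Acidolysis of the tert-butyl ester (E1 loss of isobutene) should spare the benzyl ethers, the benzyl ester and the secondary ester on short exposure, and it touches no stereocentre.

Step 19
Reactants: 33 C3 acid; 31 benzyl (S)-3-[3,4-bis(benzyloxy)phenyl]-2-hydroxypropanoate
Product: 34 decabenzyl-protected target: bis{(2R)-1-(benzyloxy)-3-[3,4-bis(benzyloxy)phenyl]-1-oxopropan-2-yl} (1R,2S)-7,8-bis(benzyloxy)-1-[3,4-bis(benzyloxy)phenyl]-1,2-dihydronaphthalene-2,3-dicarboxylate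
Conditions: 31 (1.3 equiv), PPh3, DIAD, THF, 0 → 23 °C
Reagents that add atoms: none
Why: A second Mitsunobu esterification, now with the unsaturated C3 acid as nucleophile, again inverts (S)-31 and sets the second (R) carbinol centre under near-neutral conditions that leave C2 alone.

Step 20
Reactants: 34 decabenzyl-protected target
Product: 35 target CNP0244800.2, (1R,2S)-trans, both side chains (R)
Conditions: BCl3 (30 equiv), pentamethylbenzene (30 equiv), CH2Cl2, −78 → −10 °C; H2O–THF, 0 °C; reversed-phase chromatography under Ar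
Reagents that add atoms: none
Why: In this Lewis-acid debenzylation with a non-basic cation scavenger, BCl3 ionises the eight aryl benzyl ethers and, on warming, the two benzyl esters; pentamethylbenzene takes up the benzyl cations (Friedel–Crafts) before they can alkylate the catechols, and C3=C4 (which rules out hydrogenolysis) and the two secondary esters, whose cleavage would need an α-acyl cation, should remain.

Compound list
1 | 2-bromo-3-hydroxy-4-methoxybenzaldehyde | COc1ccc(C=O)c(Br)c1O | starting material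
2 | 2-bromo-3,4-dihydroxybenzaldehyde | O=Cc1ccc(O)c(O)c1Br | intermediate
3 | 3,4-bis(benzyloxy)-2-bromobenzaldehyde | O=Cc1ccc(OCc2ccccc2)c(OCc2ccccc2)c1Br | intermediate
4 | 2-[3,4-bis(benzyloxy)-2-bromophenyl]-1,3-dioxolane | Brc1c(C2OCCO2)ccc(OCc2ccccc2)c1OCc1ccccc1 | intermediate
5 | [2,3-bis(benzyloxy)-6-(1,3-dioxolan-2-yl)phenyl]lithium (not isolated) | [Li]c1c(C2OCCO2)ccc(OCc2ccccc2)c1OCc1ccccc1 | intermediate
6 | 2,3-bis(benzyloxy)-6-(1,3-dioxolan-2-yl)benzaldehyde | O=Cc1c(C2OCCO2)ccc(OCc2ccccc2)c1OCc1ccccc1 | intermediate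
7 | triethyl phosphonoacetate | CCOC(=O)CP(=O)(OCC)OCC | starting material
8 | tert-butyl bromoacetate | CC(C)(C)OC(=O)CBr | starting material
9 | 4-tert-butyl 1-ethyl 2-(diethoxyphosphoryl)butanedioate (racemic) | CCOC(=O)C(CC(=O)OC(C)(C)C)P(=O)(OCC)OCC | intermediate
10 | 4-tert-butyl 1-ethyl (E)-2-{[2,3-bis(benzyloxy)-6-(1,3-dioxolan-2-yl)phenyl]methylidene}butanedioate | CCOC(=O)/C(CC(=O)OC(C)(C)C)=C/c1c(C2OCCO2)ccc(OCc2ccccc2)c1OCc1ccccc1 | intermediate
11 | 4-tert-butyl 1-ethyl (E)-2-{[2,3-bis(benzyloxy)-6-formylphenyl]methylidene}butanedioate (not isolated) | CCOC(=O)/C(CC(=O)OC(C)(C)C)=C/c1c(C=O)ccc(OCc2ccccc2)c1OCc1ccccc1 | intermediate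
12 | 3-tert-butyl 2-ethyl 7,8-bis(benzyloxy)naphthalene-2,3-dicarboxylate | CCOC(=O)c1cc2c(OCc3ccccc3)c(OCc3ccccc3)ccc2cc1C(=O)OC(C)(C)C | intermediate
13 | 7,8-bis(benzyloxy)-3-(tert-butoxycarbonyl)naphthalene-2-carboxylic acid | OC(=O)c1cc2c(OCc3ccccc3)c(OCc3ccccc3)ccc2cc1C(=O)OC(C)(C)C | intermediate
14 | (R)-tert-leucinol | CC(C)(C)[C@@H](N)CO | starting material
15 | tert-butyl 7,8-bis(benzyloxy)-2-{[(2R)-1-hydroxy-3,3-dimethylbutan-2-yl]carbamoyl}naphthalene-3-carboxylate | CC(C)(C)[C@@H](NC(=O)c1cc2c(OCc3ccccc3)c(OCc3ccccc3)ccc2cc1C(=O)OC(C)(C)C)CO | intermediate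
16 | primary methanesulfonate of 15 (not isolated) | CC(C)(C)[C@@H](NC(=O)c1cc2c(OCc3ccccc3)c(OCc3ccccc3)ccc2cc1C(=O)OC(C)(C)C)COS(C)(=O)=O | intermediate
17 | tert-butyl 7,8-bis(benzyloxy)-2-[(4R)-4-tert-butyl-4,5-dihydro-1,3-oxazol-2-yl]naphthalene-3-carboxylate | CC(C)(C)OC(=O)c1cc2ccc(OCc3ccccc3)c(OCc3ccccc3)c2cc1C1=N[C@H](C(C)(C)C)CO1 | intermediate
18 | 4-bromocatechol | Oc1ccc(Br)cc1O | starting material
19 | 4-bromo-1,2-bis(benzyloxy)benzene | Brc1ccc(OCc2ccccc2)c(OCc2ccccc2)c1 | intermediate
20 | 3,4-bis(benzyloxy)phenyllithium (not isolated) | [Li]c1ccc(OCc2ccccc2)c(OCc2ccccc2)c1 | intermediate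
21 | lithium aza-enolate (C2=C2′ exocyclic, N–Li, C1 configured as in 23; not isolated) | CC(C)(C)OC(=O)C1=Cc2ccc(OCc3ccccc3)c(OCc3ccccc3)c2[C@@H](c2ccc(OCc3ccccc3)c(OCc3ccccc3)c2)C1=C1N([Li])[C@H](C(C)(C)C)CO1 | intermediate
22 | (1R,2R)-cis epimer of 23 (not isolated) | CC(C)(C)OC(=O)C1=Cc2ccc(OCc3ccccc3)c(OCc3ccccc3)c2[C@@H](c2ccc(OCc3ccccc3)c(OCc3ccccc3)c2)[C@H]1C1=N[C@H](C(C)(C)C)CO1 | intermediate
23 | tert-butyl (1R,2S)-7,8-bis(benzyloxy)-1-[3,4-bis(benzyloxy)phenyl]-2-[(4R)-4-tert-butyl-4,5-dihydro-1,3-oxazol-2-yl]-1,2-dihydronaphthalene-3-carboxylate | CC(C)(C)OC(=O)C1=Cc2ccc(OCc3ccccc3)c(OCc3ccccc3)c2[C@@H](c2ccc(OCc3ccccc3)c(OCc3ccccc3)c2)[C@@H]1C1=N[C@H](C(C)(C)C)CO1 | intermediate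
24 | N-methyloxazolinium triflate of 23 (not isolated) | CC(C)(C)OC(=O)C1=Cc2ccc(OCc3ccccc3)c(OCc3ccccc3)c2[C@@H](c2ccc(OCc3ccccc3)c(OCc3ccccc3)c2)[C@@H]1C1=[N+](C)[C@H](C(C)(C)C)CO1.[O-]S(=O)(=O)C(F)(F)F | intermediate
25 | N-methyloxazolidine (epimers at C2′; not isolated) | CC(C)(C)OC(=O)C1=Cc2ccc(OCc3ccccc3)c(OCc3ccccc3)c2[C@@H](c2ccc(OCc3ccccc3)c(OCc3ccccc3)c2)[C@@H]1C1N(C)[C@H](C(C)(C)C)CO1 | intermediate
26 | tert-butyl (1R,2S)-7,8-bis(benzyloxy)-1-[3,4-bis(benzyloxy)phenyl]-2-formyl-1,2-dihydronaphthalene-3-carboxylate | CC(C)(C)OC(=O)C1=Cc2ccc(OCc3ccccc3)c(OCc3ccccc3)c2[C@@H](c2ccc(OCc3ccccc3)c(OCc3ccccc3)c2)[C@@H]1C=O | intermediate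
27 | (1R,2S)-7,8-bis(benzyloxy)-1-[3,4-bis(benzyloxy)phenyl]-3-(tert-butoxycarbonyl)-1,2-dihydronaphthalene-2-carboxylic acid | CC(C)(C)OC(=O)C1=Cc2ccc(OCc3ccccc3)c(OCc3ccccc3)c2[C@@H](c2ccc(OCc3ccccc3)c(OCc3ccccc3)c2)[C@@H]1C(=O)O | intermediate
28 | methyl (S)-glycidate | COC(=O)[C@@H]1CO1 | starting material
29 | 3,4-bis(benzyloxy)phenylmagnesium bromide (not isolated) | Br[Mg]c1ccc(OCc2ccccc2)c(OCc2ccccc2)c1 | intermediate
30 | methyl (S)-3-[3,4-bis(benzyloxy)phenyl]-2-hydroxypropanoate | COC(=O)[C@@H](O)Cc1ccc(OCc2ccccc2)c(OCc2ccccc2)c1 | intermediate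
31 | benzyl (S)-3-[3,4-bis(benzyloxy)phenyl]-2-hydroxypropanoate | O=C(OCc1ccccc1)[C@@H](O)Cc1ccc(OCc2ccccc2)c(OCc2ccccc2)c1 | intermediate
32 | C2 (R)-lactate ester, C3 tert-butyl ester, (1R,2S) | CC(C)(C)OC(=O)C1=Cc2ccc(OCc3ccccc3)c(OCc3ccccc3)c2[C@@H](c2ccc(OCc3ccccc3)c(OCc3ccccc3)c2)[C@@H]1C(=O)O[C@H](Cc1ccc(OCc2ccccc2)c(OCc2ccccc2)c1)C(=O)OCc1ccccc1 | intermediate
33 | C2 (R)-lactate ester, C3 free acid, (1R,2S) | OC(=O)C1=Cc2ccc(OCc3ccccc3)c(OCc3ccccc3)c2[C@@H](c2ccc(OCc3ccccc3)c(OCc3ccccc3)c2)[C@@H]1C(=O)O[C@H](Cc1ccc(OCc2ccccc2)c(OCc2ccccc2)c1)C(=O)OCc1ccccc1 | intermediate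
34 | decabenzyl-protected target, (1R,2S), both side chains (R) | O=C(O[C@H](Cc1ccc(OCc2ccccc2)c(OCc2ccccc2)c1)C(=O)OCc1ccccc1)C1=Cc2ccc(OCc3ccccc3)c(OCc3ccccc3)c2[C@@H](c2ccc(OCc3ccccc3)c(OCc3ccccc3)c2)[C@@H]1C(=O)O[C@H](Cc1ccc(OCc2ccccc2)c(OCc2ccccc2)c1)C(=O)OCc1ccccc1 | intermediate
35 | CNP0244800.2 | O=C(O[C@H](Cc1ccc(O)c(O)c1)C(=O)O)C1=Cc2ccc(O)c(O)c2[C@@H](c2ccc(O)c(O)c2)[C@@H]1C(=O)O[C@H](Cc1ccc(O)c(O)c1)C(=O)O | target

Total step count: 20.
Longest linear sequence: 16 steps, from 1 to 35 (steps 1–4, 6–10, 12–14, 17–20). Steps 5, 11, 15 and 16 lie on side branches.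

Steps most likely to fail

1. Step 12.
- What may go wrong: O7 donates into C1 and the peri ether crowds it, so aryl transfer to C1 may be slow enough for addition to the ester carbonyl or to C4 to compete.
- The ortho ester may also twist the oxazoline and erode facial discrimination.
- Prolonged base contact may shift the double bond, or air may rearomatise the ring.
- Fallback: remove the second acceptor and carry C3 through the dearomatisation at the alcohol oxidation level. It sets out from 17 and comes back at 23.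
- LiAlH4 (THF, 0 → 23 °C, the oxazoline is inert) should give the hydroxymethylnaphthalene F1, and TBSCl/imidazole should give its silyl ether F2.
- Addition of 20 as in step 12, a methanol quench and equilibration with KOt-Bu in t-BuOH–THF should give the trans-dihydronaphthalene F3. Here the oxazoline is the only activating and directing group.
- TBAF should give the allylic alcohol F4, MnO2 the enal F5 and Pinnick oxidation the unsaturated acid F6. Boc2O/DMAP in t-BuOH then closes the loop to 23.

2. Step 20.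
- What may go wrong: cleavage of ten benzyl groups may stall at partly protected stages.
- Freed catechols may be C-benzylated, a lactate ester may be lost on warming, and the tetracatechol may oxidise in air during isolation.
- Fallback: change from Lewis-acid ionisation to reductive benzyl–silyl exchange. It sets out from 34 and comes back at 35.
- Pd(OAc)2 (cat.), Et3SiH and Et3N in CH2Cl2 at 23 °C cleave aryl benzyl ethers and benzyl esters while sparing alkenes, and should give the deca(triethylsilyl) derivative F9.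
- The labile silyl ethers and esters of F9 are then removed with AcOH–THF–H2O under argon to give 35.

3. Step 17 (the same holds for step 19).
- What may go wrong: the oxyphosphonium salt of the β-aryl-α-hydroxy ester may eliminate towards the cinnamate.
- Participation of the electron-rich arene, or an acyloxyphosphonium pathway with the hindered acid, may leak towards retention and lower the diastereomeric purity.
- Fallback: form the ester bond at the acyl carbon, with retention at the carbinol carbon. It sets out from 27 (with 19 for the alcohol) and comes back at 32.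
- Grignard reagent 29 opens methyl (R)-glycidate as in step 15 to give the methyl (R)-lactate F7. Transesterification as in step 16 gives the benzyl (R)-lactate F8.
- Compound 27 is then coupled with F8 under Steglich conditions (EDC·HCl, DMAP, CH2Cl2, 0 °C) to give 32. Any epimerisation at C2 on activation runs towards the favoured trans isomer.
- The same alcohol F8 takes 33 to 34.

Further compounds
F1 | step 12 | {7,8-bis(benzyloxy)-2-[(4R)-4-tert-butyl-4,5-dihydro-1,3-oxazol-2-yl]naphthalen-3-yl}methanol | OCc1cc2ccc(OCc3ccccc3)c(OCc3ccccc3)c2cc1C1=N[C@H](C(C)(C)C)CO1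
F2 | step 12 | tert-butyldimethylsilyl ether of F1 | CC(C)(C)[Si](C)(C)OCc1cc2ccc(OCc3ccccc3)c(OCc3ccccc3)c2cc1C1=N[C@H](C(C)(C)C)CO1
F3 | step 12 | (1R,2S)-trans-1-aryl-3-(silyloxymethyl)-2-oxazolinyl-1,2-dihydronaphthalene | CC(C)(C)[Si](C)(C)OCC1=Cc2ccc(OCc3ccccc3)c(OCc3ccccc3)c2[C@@H](c2ccc(OCc3ccccc3)c(OCc3ccccc3)c2)[C@@H]1C1=N[C@H](C(C)(C)C)CO1
F4 | step 12 | (1R,2S)-trans allylic alcohol | OCC1=Cc2ccc(OCc3ccccc3)c(OCc3ccccc3)c2[C@@H](c2ccc(OCc3ccccc3)c(OCc3ccccc3)c2)[C@@H]1C1=N[C@H](C(C)(C)C)CO1
F5 | step 12 | (1R,2S)-trans enal | O=CC1=Cc2ccc(OCc3ccccc3)c(OCc3ccccc3)c2[C@@H](c2ccc(OCc3ccccc3)c(OCc3ccccc3)c2)[C@@H]1C1=N[C@H](C(C)(C)C)CO1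
F6 | step 12 | (1R,2S)-trans C3 carboxylic acid with C2 oxazoline | OC(=O)C1=Cc2ccc(OCc3ccccc3)c(OCc3ccccc3)c2[C@@H](c2ccc(OCc3ccccc3)c(OCc3ccccc3)c2)[C@@H]1C1=N[C@H](C(C)(C)C)CO1
F7 | step 17 | methyl (R)-3-[3,4-bis(benzyloxy)phenyl]-2-hydroxypropanoate | COC(=O)[C@H](O)Cc1ccc(OCc2ccccc2)c(OCc2ccccc2)c1
F8 | step 17 | benzyl (R)-3-[3,4-bis(benzyloxy)phenyl]-2-hydroxypropanoate | O=C(OCc1ccccc1)[C@H](O)Cc1ccc(OCc2ccccc2)c(OCc2ccccc2)c1
F9 | step 20 | deca(triethylsilyl) derivative of 35 (eight aryl silyl ethers, two silyl esters) | O=C(O[C@H](Cc1ccc(O[Si](CC)(CC)CC)c(O[Si](CC)(CC)CC)c1)C(=O)O[Si](CC)(CC)CC)C1=Cc2ccc(O[Si](CC)(CC)CC)c(O[Si](CC)(CC)CC)c2[C@@H](c2ccc(O[Si](CC)(CC)CC)c(O[Si](CC)(CC)CC)c2)[C@@H]1C(=O)O[C@H](Cc1ccc(O[Si](CC)(CC)CC)c(O[Si](CC)(CC)CC)c1)C(=O)O[Si](CC)(CC)CC
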